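**Retrosynthetic overview**
- The pyranone ring is made last: a two-atom ring expansion of (R)-β-butyrolactone by the chain β-keto ester forms the ring C3–C4 bond and the lactone C–O bond; the acid is freed in the same flask from its tert-butyl ester.
- The diene is cut between the two sp2 carbons: an (E)-alkenyl boronate plus a (Z)-α-bromo enoate (Suzuki coupling, retention on both partners).
- The boronate comes from the aldehyde, and that from the ω-hydroxy β-keto ester obtained by Claisen opening of (R)-5-methyloxepan-2-one with methyl acetate enolate.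
- Key step: (R)-5-methyloxepan-2-one comes from an enantioselective Baeyer–Villiger ring expansion of 4-methylcyclohexanone, which sets the isolated methyl stereocentre.
- Ring order: the seven-membered lactone first (transient, opened in the next step), the six-membered pyranone last; the sec-butyl and carbinol stereocentres come from (S)-2-methylbutan-1-ol and (R)-β-butyrolactone.

Assumption: the 3-acyl-4-hydroxy-5,6-dihydropyran-2-one is written as the enol tautomer of the given SMILES; its triketone tautomers are the same compound.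

**Route**

Step 1
Reactants: 1 4-methylcyclohexanone
Product: 2 (R)-5-methyloxepan-2-one
Conditions: Sc(OTf)3 (5 mol%), chiral C2-symmetric N,N′-dioxide ligand (amino-acid-derived bis-anilide, 6 mol%, antipode that gives the R lactone), Al(OiPr)3 (0.5 equiv), mCPBA (1.1 equiv), EtOAc, −20 °C
Reagents that add atoms: mCPBA (3-chloroperoxybenzoic acid), OOC(=O)c1cccc(Cl)c1
Why: Catalytic enantioselective Baeyer–Villiger oxidation (desymmetrisation): the chiral trivalent scandium complex holds the Criegee adduct so that only one of the two enantiotopic ring CH2 groups makes the 1,2-shift to oxygen, which sets the methyl-bearing carbon as R (about 90% ee is expected for 4-alkyl cyclohexanones).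

Step 2
Reactants: 2 (R)-5-methyloxepan-2-one; 3 methyl acetate
Product: 4 methyl (R)-8-hydroxy-6-methyl-3-oxooctanoate
Conditions: 3 (2.5 equiv), LiN(iPr)2 (2.5 equiv), THF, −78 °C; then 2, −78 → −40 °C; 1 M HCl quench
Reagents that add atoms: none
Why: Crossed Claisen condensation on a lactone: the lithium ester enolate adds to the lactone carbonyl, the ring opens to the keto alkoxide, and the β-keto ester is at once deprotonated by the second equivalent of enolate, which blocks over-addition; the stereocentre is not touched.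

Step 3
Reactants: 4 methyl (R)-8-hydroxy-6-methyl-3-oxooctanoate
Product: 5 methyl (R)-6-methyl-3,8-dioxooctanoate
Conditions: TEMPO (10 mol%), PhI(OAc)2 (1.1 equiv), CH2Cl2, rt
Reagents that add atoms: none
Why: Oxoammonium (TEMPO) oxidation is selective for the primary alcohol, stops at the aldehyde in dry CH2Cl2, and its mildly acidic medium avoids aldol reactions of the keto ester.

Step 4
Reactants: 5 methyl (R)-6-methyl-3,8-dioxooctanoate
Product: 6 methyl (6R,8E)-6-methyl-3-oxo-9-(4,4,5,5-tetramethyl-1,3,2-dioxaborolan-2-yl)non-8-enoate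
Conditions: CrCl2 (8 equiv), Cl2CHB(pin) (2 equiv), LiI (4 equiv), THF, rt
Reagents that add atoms: 2-(dichloromethyl)-4,4,5,5-tetramethyl-1,3,2-dioxaborolane, ClC(Cl)B1OC(C)(C)C(C)(C)O1
Why: Takai–Utimoto boryl olefination: the chromium reagent formed from the dihalomethyl boronate and divalent chromium adds only to the aldehyde (ketone, ester and the acidic CH2 are tolerated) and eliminates to the (E)-alkenyl boronate, typically >20:1 E.

Step 5
Reactants: 7 (S)-2-methylbutan-1-ol
Product: 9 tert-butyl (2Z,4S)-2-bromo-4-methylhex-2-enoate, via (S)-2-methylbutanal 8 (not isolated)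
Conditions: TEMPO (1 mol%), KBr (10 mol%), NaOCl (1.1 equiv), NaHCO3, CH2Cl2/H2O, 0 °C; CH2Cl2 layer dried (MgSO4) and added to Ph3P=CHCO2tBu (1.2 equiv) pre-treated with NBS (1.2 equiv), CH2Cl2, −20 °C → rt
Reagents that add atoms: tert-butyl 2-(triphenyl-λ5-phosphanylidene)acetate, CC(C)(C)OC(=O)C=P(c1ccccc1)(c1ccccc1)c1ccccc1; N-bromosuccinimide, O=C1CCC(=O)N1Br
Why: Anelli oxidation gives the α-chiral aldehyde without racemisation, and the Wittig reaction of the α-bromo stabilised ylide places the ester trans to the sec-butyl group (Z bromo enoate, about 9:1 or better expected, minor isomer removed by chromatography); the S centre comes from 7.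

Step 6
Reactants: 6 methyl (6R,8E)-6-methyl-3-oxo-9-(4,4,5,5-tetramethyl-1,3,2-dioxaborolan-2-yl)non-8-enoate; 9 tert-butyl (2Z,4S)-2-bromo-4-methylhex-2-enoate
Product: 10 methyl (6R,8E,10E,12S)-10-(tert-butoxycarbonyl)-6,12-dimethyl-3-oxotetradeca-8,10-dienoate
Conditions: PdCl2(dppf) (5 mol%), K3PO4 (3 equiv), THF/H2O 10:1, 40 °C
Reagents that add atoms: none
Why: Suzuki–Miyaura coupling: oxidative addition of zerovalent palladium into the activated C–Br bond and transmetalation of the alkenyl boronate both go with retention, so the sec-butyl group ends cis to the new vinyl group and trans to the ester; the phosphate base leaves both esters and both stereocentres alone.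

Step 7
Reactants: 10 methyl (6R,8E,10E,12S)-10-(tert-butoxycarbonyl)-6,12-dimethyl-3-oxotetradeca-8,10-dienoate; 11 (R)-4-methyloxetan-2-one
Product: 14 target acid CNP0281879.1, via open-chain hydroxy triketo ester 12 (not isolated), via tert-butyl ester of the target 13 (not isolated)
Conditions: Mg(OTf)2 (1.2 equiv), iPr2NEt (2.5 equiv), 11 (1.5 equiv), CH2Cl2/MeCN 4:1, 0 °C → rt; then TFA (to 25 vol%), rt
Reagents that add atoms: none
Why: Proposed new method: magnesium-templated acylative ring expansion of a β-lactone by a β-keto ester (oxetan-2-one to oxane-2,4-dione, two-atom insertion). Soft enolisation gives the chelated magnesium enolate of 10; the β-lactone carbonyl binds the same divalent magnesium centre and is C-acylated with acyl–oxygen cleavage, driven by about 23 kcal/mol of ring strain and by immediate deprotonation of triacylmethane 12. The freed secondary alkoxide sits next to the methyl ester and closes the six-membered lactone with loss of methanol to give 13; the TFA added afterwards finishes any incomplete lactonisation and removes the tert-butyl ester. The carbinol carbon is never a reaction centre, so the R configuration of 11 is kept. Closest known reaction types: MgCl2/amine soft-enolisation C-acylation of β-keto esters with acyl chlorides or acyl imidazoles, acyl–oxygen opening of β-lactones by lithium ester enolates and by magnesium or zinc alkoxides, and acylation/ring-expansion cascades of cyclic β-keto esters.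

**Compound list**

1 | 4-methylcyclohexanone | CC1CCC(=O)CC1 | starting material
2 | (R)-5-methyloxepan-2-one | O=C1CC[C@@H](C)CCO1 | intermediate
3 | methyl acetate | COC(C)=O | starting material
4 | methyl (R)-8-hydroxy-6-methyl-3-oxooctanoate | COC(=O)CC(=O)CC[C@@H](C)CCO | intermediate
5 | methyl (R)-6-methyl-3,8-dioxooctanoate | COC(=O)CC(=O)CC[C@@H](C)CC=O | intermediate
6 | methyl (6R,8E)-6-methyl-3-oxo-9-(4,4,5,5-tetramethyl-1,3,2-dioxaborolan-2-yl)non-8-enoate | COC(=O)CC(=O)CC[C@@H](C)C/C=C/B1OC(C)(C)C(C)(C)O1 | intermediate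
7 | (S)-2-methylbutan-1-ol | CC[C@H](C)CO | starting material
8 | (S)-2-methylbutanal | CC[C@H](C)C=O | intermediate
9 | tert-butyl (2Z,4S)-2-bromo-4-methylhex-2-enoate | CC[C@H](C)/C=C(\Br)C(=O)OC(C)(C)C | intermediate
10 | methyl (6R,8E,10E,12S)-10-(tert-butoxycarbonyl)-6,12-dimethyl-3-oxotetradeca-8,10-dienoate | CC[C@H](C)/C=C(\C=C\C[C@H](C)CCC(=O)CC(=O)OC)C(=O)OC(C)(C)C | intermediate
11 | (R)-4-methyloxetan-2-one ((R)-β-butyrolactone) | C[C@@H]1CC(=O)O1 | starting material
12 | methyl (6R,8E,10E,12S)-10-(tert-butoxycarbonyl)-2-[(3R)-3-hydroxybutanoyl]-6,12-dimethyl-3-oxotetradeca-8,10-dienoate (formed as its magnesium chelate) | CC[C@H](C)/C=C(\C=C\C[C@H](C)CCC(=O)C(C(=O)OC)C(=O)C[C@@H](C)O)C(=O)OC(C)(C)C | intermediate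
13 | tert-butyl (2E,4S)-2-[(1E,4R)-7-[(6R)-4-hydroxy-6-methyl-2-oxo-5,6-dihydro-2H-pyran-3-yl]-4-methyl-7-oxohept-1-en-1-yl]-4-methylhex-2-enoate | CC[C@H](C)/C=C(\C=C\C[C@H](C)CCC(=O)C1=C(O)C[C@@H](C)OC1=O)C(=O)OC(C)(C)C | intermediate
14 | (2E,4S)-2-[(1E,4R)-7-[(6R)-4-hydroxy-6-methyl-2-oxo-5,6-dihydro-2H-pyran-3-yl]-4-methyl-7-oxohept-1-en-1-yl]-4-methylhex-2-enoic acid (CNP0281879.1) | CC[C@H](C)/C=C(\C=C\C[C@H](C)CCC(=O)C1=C(O)C[C@@H](C)OC1=O)C(=O)O | target

**Step count and risks**

Total: 7 steps. Longest linear sequence: 6 steps (1, 2, 3, 4, 6, 7); step 5 is the side branch.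

Three steps most likely to fail:

1. Step 7 (the proposed new ring expansion). The enolate may attack the β-carbon of 11 instead of the carbonyl, 11 may oligomerise or eliminate to crotonate, or the lactone may not close.
Fallback with known chemistry, setting out from 2 (and using 9) and coming back at 13. Lactone 2 is opened with NaOMe in MeOH to methyl (R)-6-hydroxy-4-methylhexanoate F1. Oxidation (TEMPO, PhI(OAc)2) gives methyl (R)-4-methyl-6-oxohexanoate F2. CrCl2, Cl2CHB(pin) and LiI convert it into methyl (4R,6E)-4-methyl-7-(4,4,5,5-tetramethyl-1,3,2-dioxaborolan-2-yl)hept-6-enoate F3. Coupling with 9 (PdCl2(dppf), K3PO4) gives methyl (4R,6E,8E,10S)-8-(tert-butoxycarbonyl)-4,10-dimethyldodeca-6,8-dienoate F4. LiOH in THF/H2O at 0 °C cleaves only the methyl ester and gives (4R,6E,8E,10S)-8-(tert-butoxycarbonyl)-4,10-dimethyldodeca-6,8-dienoic acid F5. In parallel, commercial methyl (R)-3-hydroxybutanoate and excess lithium enolate of tert-butyl acetate give tert-butyl (R)-5-hydroxy-3-oxohexanoate F6, which closes in TFA to (R)-6-methyloxane-2,4-dione F7. F5 and F7 with DCC and DMAP in CH2Cl2 give the enol ester (6R)-6-methyl-2-oxo-5,6-dihydro-2H-pyran-4-yl (4R,6E,8E,10S)-8-(tert-butoxycarbonyl)-4,10-dimethyldodeca-6,8-dienoate F8. DMAP rearranges F8 in the same flask (O-to-C acyl shift) to 13, and the TFA stage of step 7 then gives 14.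

2. Step 1 (enantioselectivity for the R lactone). A simple 4-methyl group gives the catalyst little to grip, and the easily used enzymes give the S lactone. Any S lactone ends as a hard-to-remove diastereomer of 14.
Fallback, setting out from 1 and coming back at 2. Ketone 1 is deprotonated with a chiral lithium amide (lithium bis(1-phenylethyl)amide of the antipode that gives the R enol ether, LiCl, Me3SiCl present, THF, −78 °C) to (R)-trimethyl[(4-methylcyclohex-1-en-1-yl)oxy]silane F9. Ozonolysis with NaBH4 work-up gives (R)-6-hydroxy-4-methylhexanoic acid F10. Yamaguchi lactonisation (2,4,6-trichlorobenzoyl chloride, Et3N, DMAP, toluene, high dilution) returns 2.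

3. Step 6 (Suzuki coupling next to a β-keto ester). Under aqueous base the keto ester can hydrolyse and decarboxylate, or its enolate can add to the bromo enoate.
Fallback, setting out from 5 and coming back at 10. Aldehyde 5 is treated with Bu3SnCHBr2, CrCl2 and LiI (THF/DMF) to give the (E)-alkenyl stannane methyl (6R,8E)-6-methyl-3-oxo-9-(tributylstannyl)non-8-enoate F11. Base-free Stille coupling of F11 with 9 (Pd2(dba)3, AsPh3, CuI, DMF, rt) gives 10.

**Further compounds**

F1 | step 7 | methyl (R)-6-hydroxy-4-methylhexanoate | COC(=O)CC[C@@H](C)CCO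
F2 | step 7 | methyl (R)-4-methyl-6-oxohexanoate | COC(=O)CC[C@@H](C)CC=O
F3 | step 7 | methyl (4R,6E)-4-methyl-7-(4,4,5,5-tetramethyl-1,3,2-dioxaborolan-2-yl)hept-6-enoate | COC(=O)CC[C@@H](C)C/C=C/B1OC(C)(C)C(C)(C)O1
F4 | step 7 | methyl (4R,6E,8E,10S)-8-(tert-butoxycarbonyl)-4,10-dimethyldodeca-6,8-dienoate | CC[C@H](C)/C=C(\C=C\C[C@H](C)CCC(=O)OC)C(=O)OC(C)(C)C
F5 | step 7 | (4R,6E,8E,10S)-8-(tert-butoxycarbonyl)-4,10-dimethyldodeca-6,8-dienoic acid | CC[C@H](C)/C=C(\C=C\C[C@H](C)CCC(=O)O)C(=O)OC(C)(C)C
F6 | step 7 | tert-butyl (R)-5-hydroxy-3-oxohexanoate | C[C@@H](O)CC(=O)CC(=O)OC(C)(C)C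
F7 | step 7 | (R)-6-methyloxane-2,4-dione | C[C@@H]1CC(=O)CC(=O)O1
F8 | step 7 | (6R)-6-methyl-2-oxo-5,6-dihydro-2H-pyran-4-yl (4R,6E,8E,10S)-8-(tert-butoxycarbonyl)-4,10-dimethyldodeca-6,8-dienoate | CC[C@H](C)/C=C(\C=C\C[C@H](C)CCC(=O)OC1=CC(=O)O[C@H](C)C1)C(=O)OC(C)(C)C
F9 | step 1 | (R)-trimethyl[(4-methylcyclohex-1-en-1-yl)oxy]silane | C[C@H]1CC=C(O[Si](C)(C)C)CC1
F10 | step 1 | (R)-6-hydroxy-4-methylhexanoic acid | OC(=O)CC[C@@H](C)CCO
F11 | step 6 | methyl (6R,8E)-6-methyl-3-oxo-9-(tributylstannyl)non-8-enoate | COC(=O)CC(=O)CC[C@@H](C)C/C=C/[Sn](CCCC)(CCCC)CCCC
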